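## Structural features

The target is a bibenzyl: a hexasubstituted benzoic acid (ring A) joined through a CH2CH2 chain at C6 to a para-hydroxyphenyl ring (ring B). Around ring A, C1 carries the carboxylic acid, C2 a methoxy group, C3 a prenyl group, C4 a free hydroxyl, C5 a second prenyl group and C6 the arylethyl chain, so no ring position is open. There is no stereocentre, and both alkenes end in gem-dimethyl groups, so no alkene geometry has to be set. The fragile elements are the two prenyl groups ortho to the C4 hydroxyl (acid or electrophilic iodine closes them to chromans or dihydrobenzofurans) and the electron-rich acid flanked by two ortho substituents and para to a hydroxyl (prone to protodecarboxylation in hot acid). The trisubstituted alkenes also exclude hydrogenolysis and strong electrophilic oxidants. The real difficulty is regiochemical: six different neighbours in a fixed order, two ring oxygens that must end differently (methyl ether at C2, free phenol at C4), and a carboxyl between a methoxy group and an alkyl chain, where hydrolysis of an ester would be very slow. The key step uses the adjacency of C1 and C6 beside the C2 methoxy group: a C1–C6 aryne polarised by that methoxy group takes a carbon nucleophile at C6 and leaves a carbanion at C1 for carboxylation, and the C2/C4/C6 oxygen pattern of the aryne precursor is that of a phloroglucinol monomethyl ether.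

## Logic of the disconnections

21 from 20. No skeletal bond is cut; the S–O bond of the sulfonate on the C4 oxygen and the Si–O bond on ring B are broken. Both groups yield to hydroxide, to which the carboxylate, the aryl methyl ether and the prenyl groups are inert, so one operation suffices and acid is confined to a cold work-up. The demand is that a sulfonate flanked by two prenyl groups is cleaved at moderate temperature.

20 from 12, 15 and 16. The C6–CH2 bond and the C1–CO2H bond are cut together. They are adjacent and C1 lies beside the C2 methoxy group, so both trace back to the C1–C6 aryne 18, which accepts 15 at C6 and 16 at C1. The gain is large: a hexasubstituted benzoic acid becomes an iodo bis-sulfonate with the oxygen pattern of 1, and the acid is obtained free, with no hindered ester to hydrolyse. The forward step must form the aryne cleanly, control the site of nucleophile attack, and outrun ene-type reactions of the aryne with the prenyl groups.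

12 from 10 and 11. Two S–O bonds are cut. Both hydroxyls of 10 have two ortho substituents and are expected to differ by only about one pKa unit, too little for reliable site selection. Giving both the same sulfonate removes that problem, because in step 9 only the sulfonate ortho to the carbon–magnesium bond can leave; the other is a spectator that also makes the aryne more electrophilic. The demand is that the spectator survives the cold exchange and comes off in step 10.

10 from 9. The two O–CH2 acetal bonds are cut. The acetals are needed only as directing groups, and their removal exposes the phenols for step 6. The demand is acid mild enough not to close a phenol onto a neighbouring prenyl group.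

9 from 7. The C1–I bond is cut. Iodine enters through an aryllithium and not through an electrophilic iodine source, because the latter would attack the trisubstituted alkenes. The demand is ring deprotonation faster than removal of a benzylic–allylic proton.

7 from 5 and 3, and 5 from 2 and 3. The ring–CH2 bonds of the two prenyl groups are cut, C3–CH2 first and C5–CH2 second (target numbering). Direct C-prenylation of 1 would give mixtures of O- and C-alkylated and over-alkylated products, whereas successive directed metalations place each group at a defined position. The demand is attack at the primary carbon of 3.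

2 from 1. Two O–CH2 bonds are cut. The acetals turn both hydroxyls of 1 into chelating directing groups in one step.

15 from 14, and 14 from 13. The C–Mg bond and the O–Si bond are cut. The bulky silyl ether is the only change needed to make the bromide compatible with magnesium.

## Other disconnections considered

Alternative 1: The cut runs through C5–C6 and C2–C3 and divides ring A into a C3–C4–C5 unit, the symmetric ketone A2, and a C6–C1–C2 unit, the chloroalkylidene malonate A3. In the forward step the enolate of A2 would displace chloride from A3 by addition–elimination, the second α-carbon would close onto one ester (Dieckmann), and enolisation would give the resorcylate A1.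
- In favour: ring A is built from acyclic pieces, so every position is fixed by connectivity. The symmetry of A2 removes any regiochemical question for the prenyl groups, and no cryogenic organometallic step is needed. On positional certainty at C3, C5 and C6 it is the equal of the chosen plan, and on operational simplicity of the ring-forming step it is the better.
- Against: A1 has both C2–OH and C4–OH free, and the C2 hydroxyl is the hydrogen-bonded, less reactive one. Methylating it alone needs protection and later release of C4–OH. The methyl ester between two ortho substituents must then be hydrolysed under forcing conditions that endanger the electron-rich acid.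
- Against, in the key step: bond formation at the fully substituted β-carbon of A3 is crowded, and O-acylation of the enolate (pyranone formation) competes with the Dieckmann closure.
- Comparison: the chosen plan has the methyl ether in place from the start and delivers the free acid, at the price of aryne chemistry next to prenyl groups. Step counts become comparable once the extra oxygen differentiation and ester cleavage are added.

Alternative 2: The cut is through C2–C3 and C4–C5, with C1–C2 broken and re-formed. Cyclobutenone A5 would open thermally to a vinylketene, add siloxyalkyne A6 by [2+2], and give phenol A4 after 4π opening, 6π closure and tautomerisation (Danheiser benzannulation).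
- In favour: the cascade is neutral and thermal, and it tolerates prenyl groups and silyl ethers. Its orientation follows from ketene–ynol ether polarity. The two ring oxygens emerge differentiated (C2 free, C4 silylated); on this point it is better than the chosen plan, which must mask C4–O with a second sulfonate.
- Against: A4 carries hydrogen at C1, so the carboxyl must still be introduced by formylation, O-methylation and aldehyde oxidation in the presence of two oxidisable alkenes, three to four further steps. The usual ketene–alkyne route to a 2,3-dialkylcyclobutenone such as A5 has its own regiochemical ambiguity, and A6 is moisture-sensitive.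
- Comparison: the chosen key step completes all six positions of ring A and this one only five. It avoids basic organometallics near sulfonates, which is a mechanistic advantage, but its step economy is poorer.

Alternative 3: The cut is through C3–C4 and C5–C6. Pyrone A8 (supplying C3, C2, C1 and C6) and siloxyalkyne A6 (supplying C4 and C5) would combine in an inverse-demand Diels–Alder reaction, and the bridged lactone would lose 16 to give benzoate A7.
- In favour: like the chosen plan it installs all six substituents in one step, including the C1 carboxyl carbon and the C2 methyl ether, and on that point it is the equal. The nucleophilic, prenyl-bearing alkyne carbon matches the pyrone carbon activated by both lactone and ester, and loss of 16 is irreversible. It has no competition between nucleophile addition and ene reaction, which is a point in its favour over the aryne.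
- Against: A8 is fully substituted at both diene termini and its 4-methoxy group donates into the diene, so the cycloaddition would need temperatures at which A6 can isomerise to a silylketene. A8 itself needs a multistep synthesis with an ambiguous O-methylation. A7 is again a methyl ester between two ortho substituents, whereas the chosen plan gives the acid directly.
- Comparison: the longer route to A8 and the ester cleavage make its step economy the weaker.

Key step: step 9

Remark: 13 is taken as purchasable 4-(2-bromoethyl)phenol, the bromide corresponding to tyrosol; aryl arenesulfonates are assumed inert to Grignard reagents at −78 °C, as the exchange in step 9 requires.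

## Route

Step 1
Reactants: 1 5-methoxyresorcinol (5-methoxybenzene-1,3-diol)
Product: 2 1-methoxy-3,5-bis(methoxymethoxy)benzene
Conditions: MOMCl (2.5 equiv), iPr2NEt (3 equiv), CH2Cl2, 0 °C to rt
Reagents that add atoms: chloromethyl methyl ether (MOMCl), COCCl
Why: Base-mediated O-alkylation of both phenols (Williamson-type acetal protection) should be clean on this unhindered resorcinol; the two methoxymethyl ethers serve as chelating ortho-directing groups for steps 2 to 4.

Step 2
Reactants: 2 1-methoxy-3,5-bis(methoxymethoxy)benzene; 3 prenyl bromide (1-bromo-3-methylbut-2-ene)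
Product: 5 5-methoxy-1,3-bis(methoxymethoxy)-2-(3-methylbut-2-enyl)benzene, via aryllithium 4 (not isolated)
Conditions: n-BuLi (1.1 equiv), THF, 0 °C, 1 h; CuBr·SMe2 (10 mol%), 3 (1.3 equiv), −78 °C to rt
Reagents that add atoms: none
Why: Directed ortho-metalation removes the proton between the two acetal oxygens, the site activated by the two strongest directing groups, to give 4; copper-catalysed allylic substitution on 3 at its primary carbon then installs the linear prenyl group at the future C5.

Step 3
Reactants: 5 5-methoxy-1,3-bis(methoxymethoxy)-2-(3-methylbut-2-enyl)benzene; 3 prenyl bromide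
Product: 7 1-methoxy-3,5-bis(methoxymethoxy)-2,4-bis(3-methylbut-2-enyl)benzene, via aryllithium 6 (not isolated)
Conditions: n-BuLi (1.2 equiv), TMEDA (1.2 equiv), THF, 0 °C, 1 h; CuBr·SMe2 (10 mol%), 3 (1.5 equiv), −78 °C to rt
Reagents that add atoms: none
Why: A second directed ortho-metalation at one of the two equivalent ring positions flanked by an acetal oxygen and the methoxy group, then the same copper-catalysed allylation; deprotonation within the oxygen-chelated aggregate should outrun removal of the benzylic–allylic protons, and any step-2 isomer prenylated beside the methoxy group converges on 7 here.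

Step 4
Reactants: 7 1-methoxy-3,5-bis(methoxymethoxy)-2,4-bis(3-methylbut-2-enyl)benzene
Product: 9 1-iodo-2-methoxy-4,6-bis(methoxymethoxy)-3,5-bis(3-methylbut-2-enyl)benzene, via aryllithium 8 (not isolated)
Conditions: n-BuLi (1.3 equiv), TMEDA (1.3 equiv), THF, −20 to 0 °C; I2 (1.4 equiv) in THF, −78 °C; aq. Na2S2O3
Reagents that add atoms: iodine, II
Why: A third directed ortho-metalation at the only ring hydrogen left, between a methoxymethoxy and the methoxy group, and iodinolysis of the carbon–lithium bond at −78 °C; this avoids electrophilic iodinating agents that would engage the alkenes, and no free phenol is present to cyclise onto an iodonium ion.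

Step 5
Reactants: 9 1-iodo-2-methoxy-4,6-bis(methoxymethoxy)-3,5-bis(3-methylbut-2-enyl)benzene
Product: 10 4-iodo-5-methoxy-2,6-bis(3-methylbut-2-enyl)benzene-1,3-diol
Conditions: 3 M aq. HCl (5 equiv), MeOH, 40 °C, argon; NaHCO3 quench at full conversion
Reagents that add atoms: none
Why: Acid-catalysed acetal exchange with methanol releases both phenols; dilute acid, moderate temperature and a bicarbonate quench are chosen because stronger acid would close each liberated hydroxyl onto an ortho prenyl group.

Step 6
Reactants: 10 4-iodo-5-methoxy-2,6-bis(3-methylbut-2-enyl)benzene-1,3-diol; 11 4-chlorobenzenesulfonyl chloride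
Product: 12 4-iodo-5-methoxy-2,6-bis(3-methylbut-2-enyl)-1,3-phenylene bis(4-chlorobenzenesulfonate)
Conditions: 11 (2.6 equiv), Et3N (4 equiv), DMAP (0.2 equiv), CH2Cl2, 0 °C to rt
Reagents that add atoms: none
Why: Amine-mediated sulfonylation of phenols with nucleophilic catalysis by DMAP; both hydroxyls are esterified on purpose, since they could not be told apart reliably, whereas step 9 distinguishes the two sulfonates by mechanism.

Step 7
Reactants: 13 4-(2-bromoethyl)phenol
Product: 14 [4-(2-bromoethyl)phenoxy]triisopropylsilane
Conditions: TIPSCl (1.2 equiv), imidazole (2 equiv), CH2Cl2, rt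
Reagents that add atoms: chlorotriisopropylsilane (TIPSCl), CC(C)[Si](Cl)(C(C)C)C(C)C
Why: Imidazole-promoted silyl ether formation at the phenol; the primary bromide is inert under these conditions, and the bulky silyl ether withstands Grignard formation and step 9.

Step 8
Reactants: 14 [4-(2-bromoethyl)phenoxy]triisopropylsilane
Product: 15 2-[4-(triisopropylsilyloxy)phenyl]ethylmagnesium bromide (titrated THF solution, used at once)
Conditions: Mg turnings (1.5 equiv), BrCH2CH2Br (cat.), THF, 30–40 °C, slow addition
Reagents that add atoms: magnesium, [Mg]
Why: Oxidative insertion of magnesium into the primary C–Br bond (Grignard formation); slow addition limits Wurtz coupling.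

Step 9
Reactants: 12 4-iodo-5-methoxy-2,6-bis(3-methylbut-2-enyl)-1,3-phenylene bis(4-chlorobenzenesulfonate); 15 2-[4-(triisopropylsilyloxy)phenyl]ethylmagnesium bromide; 16 carbon dioxide
Product: 20 4-(4-chlorobenzenesulfonyloxy)-2-methoxy-3,5-bis(3-methylbut-2-enyl)-6-{2-[4-(triisopropylsilyloxy)phenyl]ethyl}benzoic acid, via magnesiated bis-sulfonate 17 (not isolated), via aryne 18 (not isolated), via arylmagnesium bromide 19 (not isolated)
Conditions: iPrMgCl (1.05 equiv), THF (0.05 M), −78 °C, 30 min; 15 (3 equiv), −78 °C to rt, 3 h; CO2 (dry gas), −40 °C to rt; 1 M HCl, 0 °C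
Reagents that add atoms: none
Why: Isopropylmagnesium chloride exchanges the iodine, which is activated by the flanking methoxy and sulfonyloxy groups, at −78 °C to give 17 and 2-iodopropane. On warming, 17 loses the sulfonate ortho to magnesium and forms aryne 18 across C1–C6, while the second sulfonate has no metal beside it and stays as a spectator. Grignard reagent 15 adds to 18 at C6 because the inductively withdrawing C2 methoxy group polarises and distorts the triple bond, so that attack at the distal carbon leaves the carbanion at C1, where the methoxy oxygen stabilises and chelates magnesium; this should outweigh the modest hindrance of the C5 prenyl CH2 and the weak opposing pull of the remote sulfonate. Arylmagnesium 19 is then carboxylated by 16, which is small enough to reach a carbon flanked by the methoxy group and the new chain, and cold acid gives 20. The closest known reaction type is aryne generation from 2-iodoaryl arenesulfonates by iodine–magnesium exchange, addition of a magnesium nucleophile to the aryne and electrophilic trapping of the resulting arylmagnesium. No ring is closed and no stereocentre is formed. The step needs site selectivity of addition, secured by the C2 methoxy group, and chemoselectivity for nucleophile addition over ene reaction with prenyl groups and over attack at sulfonyl sulfur, secured by an excess of 15, dilution, exchange at −78 °C and no more than 1.05 equivalents of the isopropyl reagent. Any loss of the spectator sulfonate to excess Grignard reagent is harmless, since step 10 removes that group in any case.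

Step 10
Reactants: 20 4-(4-chlorobenzenesulfonyloxy)-2-methoxy-3,5-bis(3-methylbut-2-enyl)-6-{2-[4-(triisopropylsilyloxy)phenyl]ethyl}benzoic acid
Product: 21 4-hydroxy-6-[2-(4-hydroxyphenyl)ethyl]-2-methoxy-3,5-bis(3-methylbut-2-enyl)benzoic acid (CNP0254933.0)
Conditions: KOH (12 equiv), EtOH–H2O 4:1, 70 °C, argon; 1 M HCl to pH 3, 0 °C
Reagents that add atoms: none
Why: Alkaline hydrolysis: hydroxide attacks sulfur of the aryl sulfonate and silicon of the aryl silyl ether and releases both phenoxides, while carboxylate, methyl ether and prenyl groups are inert to base. Cold acidification returns the acid without the hot acid that would risk chroman formation or decarboxylation.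

## Compound list

1 | 5-methoxyresorcinol (5-methoxybenzene-1,3-diol) | COc1cc(O)cc(O)c1 | starting material
2 | 1-methoxy-3,5-bis(methoxymethoxy)benzene | COCOc1cc(OC)cc(OCOC)c1 | intermediate
3 | prenyl bromide (1-bromo-3-methylbut-2-ene) | CC(C)=CCBr | starting material
4 | 4-methoxy-2,6-bis(methoxymethoxy)phenyllithium | [Li]c1c(OCOC)cc(OC)cc1OCOC | intermediate
5 | 5-methoxy-1,3-bis(methoxymethoxy)-2-(3-methylbut-2-enyl)benzene | COCOc1cc(OC)cc(OCOC)c1CC=C(C)C | intermediate
6 | 6-methoxy-2,4-bis(methoxymethoxy)-3-(3-methylbut-2-enyl)phenyllithium | [Li]c1c(OC)cc(OCOC)c(CC=C(C)C)c1OCOC | intermediate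
7 | 1-methoxy-3,5-bis(methoxymethoxy)-2,4-bis(3-methylbut-2-enyl)benzene | COc1cc(OCOC)c(CC=C(C)C)c(OCOC)c1CC=C(C)C | intermediate
8 | 2-methoxy-4,6-bis(methoxymethoxy)-3,5-bis(3-methylbut-2-enyl)phenyllithium | [Li]c1c(OC)c(CC=C(C)C)c(OCOC)c(CC=C(C)C)c1OCOC | intermediate
9 | 1-iodo-2-methoxy-4,6-bis(methoxymethoxy)-3,5-bis(3-methylbut-2-enyl)benzene | COc1c(I)c(OCOC)c(CC=C(C)C)c(OCOC)c1CC=C(C)C | intermediate
10 | 4-iodo-5-methoxy-2,6-bis(3-methylbut-2-enyl)benzene-1,3-diol | COc1c(I)c(O)c(CC=C(C)C)c(O)c1CC=C(C)C | intermediate
11 | 4-chlorobenzenesulfonyl chloride | O=S(=O)(Cl)c1ccc(Cl)cc1 | starting material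
12 | 4-iodo-5-methoxy-2,6-bis(3-methylbut-2-enyl)-1,3-phenylene bis(4-chlorobenzenesulfonate) | COc1c(I)c(OS(=O)(=O)c2ccc(Cl)cc2)c(CC=C(C)C)c(OS(=O)(=O)c2ccc(Cl)cc2)c1CC=C(C)C | intermediate
13 | 4-(2-bromoethyl)phenol | Oc1ccc(CCBr)cc1 | starting material
14 | [4-(2-bromoethyl)phenoxy]triisopropylsilane | CC(C)[Si](Oc1ccc(CCBr)cc1)(C(C)C)C(C)C | intermediate
15 | 2-[4-(triisopropylsilyloxy)phenyl]ethylmagnesium bromide | CC(C)[Si](Oc1ccc(CC[Mg]Br)cc1)(C(C)C)C(C)C | intermediate
16 | carbon dioxide | O=C=O | starting material
17 | [2,4-bis(4-chlorobenzenesulfonyloxy)-6-methoxy-3,5-bis(3-methylbut-2-enyl)phenyl]magnesium chloride | COc1c([Mg]Cl)c(OS(=O)(=O)c2ccc(Cl)cc2)c(CC=C(C)C)c(OS(=O)(=O)c2ccc(Cl)cc2)c1CC=C(C)C | intermediate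
18 | 3-methoxy-4,6-bis(3-methylbut-2-enyl)-1,2-didehydrobenzen-5-yl 4-chlorobenzenesulfonate (aryne) | COC1=C(CC=C(C)C)C(OS(=O)(=O)c2ccc(Cl)cc2)=C(CC=C(C)C)C#C1 | intermediate
19 | {4-(4-chlorobenzenesulfonyloxy)-2-methoxy-3,5-bis(3-methylbut-2-enyl)-6-[2-(4-triisopropylsilyloxyphenyl)ethyl]phenyl}magnesium bromide | COc1c([Mg]Br)c(CCc2ccc(O[Si](C(C)C)(C(C)C)C(C)C)cc2)c(CC=C(C)C)c(OS(=O)(=O)c2ccc(Cl)cc2)c1CC=C(C)C | intermediate
20 | 4-(4-chlorobenzenesulfonyloxy)-2-methoxy-3,5-bis(3-methylbut-2-enyl)-6-{2-[4-(triisopropylsilyloxy)phenyl]ethyl}benzoic acid | COc1c(C(=O)O)c(CCc2ccc(O[Si](C(C)C)(C(C)C)C(C)C)cc2)c(CC=C(C)C)c(OS(=O)(=O)c2ccc(Cl)cc2)c1CC=C(C)C | intermediate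
21 | 4-hydroxy-6-[2-(4-hydroxyphenyl)ethyl]-2-methoxy-3,5-bis(3-methylbut-2-enyl)benzoic acid | COc1c(CC=C(C)C)c(O)c(CC=C(C)C)c(CCc2ccc(O)cc2)c1C(=O)O | target

## Step count and least certain steps

Total step count: 10. Longest linear sequence: 8 steps (1, 2, 3, 4, 5, 6, 9, 10); steps 7 and 8 are the side branch.

Step 9 (key step). What may go wrong:
- addition of 15 at C1 instead of C6, if the bulk of the C5 prenyl group erodes the control by the C2 methoxy group;
- consumption of the aryne by ene reaction with prenyl groups of a second molecule;
- attack of a Grignard reagent at sulfonyl sulfur before elimination;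
- incorporation of an isopropyl group if the exchange reagent is in excess.

Fallback (sets out from 7, returns at 21): the aryne is given up and the two bonds are made one after the other.
- Aryllithium 8, generated as in step 4, is quenched with 2-(trimethylsilyl)ethyl chloroformate to give 2-(trimethylsilyl)ethyl 2-methoxy-4,6-bis(methoxymethoxy)-3,5-bis(3-methylbut-2-enyl)benzoate F1.
- Acetal cleavage as in step 5 gives 2-(trimethylsilyl)ethyl 4,6-dihydroxy-2-methoxy-3,5-bis(3-methylbut-2-enyl)benzoate F2. Here the C6 hydroxyl is held in a hydrogen bond to the ester carbonyl, so the two phenols are differentiated.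
- Silylation (TIPSOTf, 2,6-lutidine, −78 °C) should therefore go to the C4 hydroxyl and give 2-(trimethylsilyl)ethyl 6-hydroxy-2-methoxy-3,5-bis(3-methylbut-2-enyl)-4-(triisopropylsilyloxy)benzoate F3.
- Triflation of the chelated phenol (Tf2O, pyridine) gives 2-(trimethylsilyl)ethyl 2-methoxy-3,5-bis(3-methylbut-2-enyl)-6-(trifluoromethanesulfonyloxy)-4-(triisopropylsilyloxy)benzoate F4.
- Negishi coupling (Pd(OAc)2, SPhos, THF) with {2-[4-(triisopropylsilyloxy)phenyl]ethyl}zinc chloride F5, made from 15 and ZnCl2, forms the C6–CH2 bond in 2-(trimethylsilyl)ethyl 2-methoxy-3,5-bis(3-methylbut-2-enyl)-4-(triisopropylsilyloxy)-6-{2-[4-(triisopropylsilyloxy)phenyl]ethyl}benzoate F6.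
- TBAF then removes the silylethyl ester and both silyl ethers in one operation and gives 21.

Step 10. What may go wrong: slow substitution at sulfur of the sulfonate shielded by two prenyl groups, and air oxidation of the electron-rich phenoxide on prolonged heating. Fallback (sets out from 20, returns at 21): nucleophilic attack at sulfur is replaced by single-electron reductive S–O scission and the unmasking is staged. Mg in MeOH at rt gives 4-hydroxy-2-methoxy-3,5-bis(3-methylbut-2-enyl)-6-{2-[4-(triisopropylsilyloxy)phenyl]ethyl}benzoic acid F7, and TBAF in THF then cleaves the remaining silyl ether to give 21.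

Step 5. What may go wrong: acid-catalysed closure of a liberated phenol onto a neighbouring prenyl group, and loss of iodine by ipso-protonation of the very electron-rich ring. Fallback (sets out from 9, returns at 10): the protic acid is replaced by aprotic silyl transfer. TMSOTf with 2,2′-bipyridyl in MeCN converts the aryl acetals into the silyl ethers, giving 1-iodo-2-methoxy-3,5-bis(3-methylbut-2-enyl)-4,6-bis(trimethylsilyloxy)benzene F8, and K2CO3 in MeOH releases 10, so the free phenols never meet acid.

Step 4. What may go wrong: removal of a benzylic–allylic proton of a prenyl group in competition with ring metalation, leading to side-chain iodination or alkene migration. Fallback (sets out from 7, returns at 9): metalation is replaced by electrophilic aromatic substitution with N-iodosuccinimide in MeCN at 0 °C. All three oxygens direct to the single free position, and with both phenols still masked no iodoetherification is possible. No new compound arises (F0).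

Step 2. What may go wrong: allylic transposition (attack at the tertiary terminus of 3, giving the 1,1-dimethylallyl isomer) and partial metalation beside the methoxy group. Fallback (sets out from 2, returns at 5): aryllithium 4 is quenched with allyl bromide, for which both modes of substitution give the same product, 2-allyl-5-methoxy-1,3-bis(methoxymethoxy)benzene F9. Cross-metathesis with excess 2-methylbut-2-ene (second-generation Grubbs catalyst, CH2Cl2, 40 °C) then gives 5.

## Further compounds

F1 | step 9 | 2-(trimethylsilyl)ethyl 2-methoxy-4,6-bis(methoxymethoxy)-3,5-bis(3-methylbut-2-enyl)benzoate | COc1c(C(=O)OCC[Si](C)(C)C)c(OCOC)c(CC=C(C)C)c(OCOC)c1CC=C(C)C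
F2 | step 9 | 2-(trimethylsilyl)ethyl 4,6-dihydroxy-2-methoxy-3,5-bis(3-methylbut-2-enyl)benzoate | COc1c(C(=O)OCC[Si](C)(C)C)c(O)c(CC=C(C)C)c(O)c1CC=C(C)C
F3 | step 9 | 2-(trimethylsilyl)ethyl 6-hydroxy-2-methoxy-3,5-bis(3-methylbut-2-enyl)-4-(triisopropylsilyloxy)benzoate | COc1c(C(=O)OCC[Si](C)(C)C)c(O)c(CC=C(C)C)c(O[Si](C(C)C)(C(C)C)C(C)C)c1CC=C(C)C
F4 | step 9 | 2-(trimethylsilyl)ethyl 2-methoxy-3,5-bis(3-methylbut-2-enyl)-6-(trifluoromethanesulfonyloxy)-4-(triisopropylsilyloxy)benzoate | COc1c(C(=O)OCC[Si](C)(C)C)c(OS(=O)(=O)C(F)(F)F)c(CC=C(C)C)c(O[Si](C(C)C)(C(C)C)C(C)C)c1CC=C(C)C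
F5 | step 9 | {2-[4-(triisopropylsilyloxy)phenyl]ethyl}zinc chloride | CC(C)[Si](Oc1ccc(CC[Zn]Cl)cc1)(C(C)C)C(C)C
F6 | step 9 | 2-(trimethylsilyl)ethyl 2-methoxy-3,5-bis(3-methylbut-2-enyl)-4-(triisopropylsilyloxy)-6-{2-[4-(triisopropylsilyloxy)phenyl]ethyl}benzoate | COc1c(C(=O)OCC[Si](C)(C)C)c(CCc2ccc(O[Si](C(C)C)(C(C)C)C(C)C)cc2)c(CC=C(C)C)c(O[Si](C(C)C)(C(C)C)C(C)C)c1CC=C(C)C
F7 | step 10 | 4-hydroxy-2-methoxy-3,5-bis(3-methylbut-2-enyl)-6-{2-[4-(triisopropylsilyloxy)phenyl]ethyl}benzoic acid | COc1c(C(=O)O)c(CCc2ccc(O[Si](C(C)C)(C(C)C)C(C)C)cc2)c(CC=C(C)C)c(O)c1CC=C(C)C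
F8 | step 5 | 1-iodo-2-methoxy-3,5-bis(3-methylbut-2-enyl)-4,6-bis(trimethylsilyloxy)benzene | COc1c(I)c(O[Si](C)(C)C)c(CC=C(C)C)c(O[Si](C)(C)C)c1CC=C(C)C
F0 | step 4 | none | none
F9 | step 2 | 2-allyl-5-methoxy-1,3-bis(methoxymethoxy)benzene | COCOc1cc(OC)cc(OCOC)c1CC=C
A1 | alternative 1 | methyl 2,4-dihydroxy-3,5-bis(3-methylbut-2-enyl)-6-{2-[4-(triisopropylsilyloxy)phenyl]ethyl}benzoate | COC(=O)c1c(O)c(CC=C(C)C)c(O)c(CC=C(C)C)c1CCc1ccc(O[Si](C(C)C)(C(C)C)C(C)C)cc1
A2 | alternative 1 | 2,10-dimethylundeca-2,9-dien-6-one | CC(C)=CCCC(=O)CCC=C(C)C
A3 | alternative 1 | dimethyl 2-{1-chloro-3-[4-(triisopropylsilyloxy)phenyl]propylidene}propanedioate | COC(=O)C(C(=O)OC)=C(Cl)CCc1ccc(O[Si](C(C)C)(C(C)C)C(C)C)cc1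
A4 | alternative 2 | 2,4-bis(3-methylbut-2-enyl)-3-(triisopropylsilyloxy)-5-{2-[4-(triisopropylsilyloxy)phenyl]ethyl}phenol | Oc1cc(CCc2ccc(O[Si](C(C)C)(C(C)C)C(C)C)cc2)c(CC=C(C)C)c(O[Si](C(C)C)(C(C)C)C(C)C)c1CC=C(C)C
A5 | alternative 2 | 2-(3-methylbut-2-enyl)-3-{2-[4-(triisopropylsilyloxy)phenyl]ethyl}cyclobut-2-en-1-one | O=C1CC(CCc2ccc(O[Si](C(C)C)(C(C)C)C(C)C)cc2)=C1CC=C(C)C
A6 | alternative 2 | triisopropyl[(5-methylhex-4-en-1-yn-1-yl)oxy]silane | CC(C)=CCC#CO[Si](C(C)C)(C(C)C)C(C)C
A7 | alternative 3 | methyl 2-methoxy-3,5-bis(3-methylbut-2-enyl)-4-(triisopropylsilyloxy)-6-{2-[4-(triisopropylsilyloxy)phenyl]ethyl}benzoate | COC(=O)c1c(OC)c(CC=C(C)C)c(O[Si](C(C)C)(C(C)C)C(C)C)c(CC=C(C)C)c1CCc1ccc(O[Si](C(C)C)(C(C)C)C(C)C)cc1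
A8 | alternative 3 | methyl 4-methoxy-3-(3-methylbut-2-enyl)-2-oxo-6-{2-[4-(triisopropylsilyloxy)phenyl]ethyl}-2H-pyran-5-carboxylate | COC(=O)C1=C(CCc2ccc(O[Si](C(C)C)(C(C)C)C(C)C)cc2)OC(=O)C(CC=C(C)C)=C1OC
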